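**Retrosynthetic overview**
- Botcinin K ⇐ C3 silyl ether of the bicyclic lactone: the octenoate is put on O7 after ring B (the δ-lactone) is closed.
- Ring B ⇐ keto-aldehyde of the finished tetrahydropyran: a chelation-controlled anti Mukaiyama aldol adds C1–C2 at C3, then the thioester lactonises onto O5.
- Ring A (the tetrahydropyran) ⇐ acyclic epoxy alcohol: 6-exo epoxide opening by the tertiary C4–OH at C8, with inversion, makes the bis-tertiary ether.
- Chain C3–C10 ⇐ α-hydroxy-β-keto ester + tiglic aldehyde (titanium syn aldol, then 1,3-syn reduction).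
- Key disconnection C4–C5: crossed benzoin of propanal (as a propionyl anion, via its Breslow intermediate) with the ketone of methyl pyruvate, setting the C4 quaternary carbinol. Ring order: A, then B.

Atom labels C1–C10 follow botcinin numbering (C1 lactone carbonyl, C9 acetyl carbonyl).
Assumption: the facial sense of the catalyst-controlled step 5 is taken from the usual selectivity models; if it turns out opposite, the enantiomeric catalyst is used.

**Step 1**
Reactants: 1 propanal; 2 methyl pyruvate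
Product: 3 methyl (2S)-2-hydroxy-2-methyl-3-oxopentanoate
Conditions: cis-2-(pentafluorophenyl)-5a,10b-dihydro-4H,6H-indeno[2,1-b][1,2,4]triazolo[4,3-d][1,4]oxazin-2-ium tetrafluoroborate (10 mol %, enantiomer giving the (2S) product), iPr2NEt (20 mol %), 2 (1.5 equiv), CH2Cl2, 4 Å MS, 0 °C to rt
Reagents that add atoms: none
Why: NHC-catalysed crossed benzoin (aldehyde–ketone acyloin) reaction in which the Breslow intermediate of propanal adds as an acyl anion to the activated ketone carbonyl of the α-keto ester, forming C4–C5, with the chiral triazolium choosing the ketone face and so setting the C4 quaternary carbinol.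

**Step 2**
Reactants: 3 methyl (2S)-2-hydroxy-2-methyl-3-oxopentanoate; 4 (2E)-2-methylbut-2-enal
Product: 5 methyl (2S,4R,5R,6E)-2,5-dihydroxy-2,4,6-trimethyl-3-oxooct-6-enoate
Conditions: TiCl4 (1.1 equiv), iPr2NEt (2.5 equiv), CH2Cl2, −78 °C; then 4 (1.5 equiv), −78 to −40 °C; aq. NH4Cl
Reagents that add atoms: none
Why: Titanium-mediated syn aldol through a Zimmerman–Traxler chair: the Z enolate is held in a five-membered chelate by the C4 titanium alkoxide and the ester carbonyl caps one apical site, so the aldehyde is delivered on the C4-methyl face, giving C6/C7 syn and C4/C6 anti.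

**Step 3**
Reactants: 5 methyl (2S,4R,5R,6E)-2,5-dihydroxy-2,4,6-trimethyl-3-oxooct-6-enoate
Product: 6 methyl (2S,3S,4R,5R,6E)-2,3,5-trihydroxy-2,4,6-trimethyloct-6-enoate
Conditions: Et2BOMe, NaBH4, THF/MeOH (4:1), −78 °C; AcOH, then MeOH azeotrope
Reagents that add atoms: none
Why: Narasaka–Prasad reduction: the β-hydroxy ketone forms a six-membered boron chelate and external hydride adds axially, giving the 1,3-syn diol and so the C5 carbinol syn to C7–OH.

**Step 4**
Reactants: 6 methyl (2S,3S,4R,5R,6E)-2,3,5-trihydroxy-2,4,6-trimethyloct-6-enoate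
Product: 7 methyl (2S,3S,4R,5R,6E)-2-hydroxy-2,4,6-trimethyl-3,5-bis(triethylsilyloxy)oct-6-enoate
Conditions: Et3SiCl (2.5 equiv), imidazole, DMF, 0 °C to rt
Reagents that add atoms: chlorotriethylsilane CC[Si](Cl)(CC)CC
Why: Silylation of the two secondary hydroxyls only (the tertiary C4–OH is too hindered), which stops δ-lactonisation onto the ester and blocks O5 as a 5-exo competitor in the later epoxide opening.

**Step 5**
Reactants: 7 methyl (2S,3S,4R,5R,6E)-2-hydroxy-2,4,6-trimethyl-3,5-bis(triethylsilyloxy)oct-6-enoate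
Product: 8 methyl (2S,3S,4S,5R)-5-[(2R,3S)-2,3-dimethyloxiran-2-yl]-2-hydroxy-2,4-dimethyl-3,5-bis(triethylsilyloxy)pentanoate
Conditions: 1,2:4,5-di-O-isopropylidene-β-L-erythro-2,3-hexodiulo-2,6-pyranose (30 mol %), KHSO5 (Oxone), K2CO3, Bu4NHSO4, MeCN/CH2(OMe)2/aq. Na2B4O7 buffer (pH 10.5), 0 °C
Reagents that add atoms: potassium peroxymonosulfate [K+].[O-]S(=O)(=O)OO
Why: Shi asymmetric epoxidation (chiral dioxirane, spiro transition state) of the only alkene, with reagent control putting the epoxide oxygen on the face syn to the C7 silyloxy group of the extended chain, which is the epoxide needed for inversion at C8.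

**Step 6**
Reactants: 8 methyl (2S,3S,4S,5R)-5-[(2R,3S)-2,3-dimethyloxiran-2-yl]-2-hydroxy-2,4-dimethyl-3,5-bis(triethylsilyloxy)pentanoate
Product: 9 methyl (2S,3S,4R,5R,6S)-6-[(1S)-1-hydroxyethyl]-2,4,6-trimethyl-3,5-bis(triethylsilyloxy)oxane-2-carboxylate
Conditions: (1S)-10-camphorsulfonic acid (10 mol %), CH2Cl2, 0 °C
Reagents that add atoms: none
Why: Acid-catalysed 6-exo-tet epoxide-opening cyclisation: the tertiary C4–OH attacks the tertiary epoxide carbon C8 (Markovnikov and Baldwin-favoured) with inversion, closing ring A and setting the second quaternary ether carbon with its methyl axial and cis to the C4 methyl.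

**Step 7**
Reactants: 9 methyl (2S,3S,4R,5R,6S)-6-[(1S)-1-hydroxyethyl]-2,4,6-trimethyl-3,5-bis(triethylsilyloxy)oxane-2-carboxylate
Product: 10 (1S)-1-[(2S,3R,4S,5S,6R)-6-(hydroxymethyl)-2,4,6-trimethyl-3,5-bis(triethylsilyloxy)oxan-2-yl]ethan-1-ol
Conditions: iBu2AlH (4 equiv), CH2Cl2, −78 to 0 °C; aq. KNaC4H4O6
Reagents that add atoms: none
Why: Hydride reduction of the methyl ester to the primary alcohol; silyl ethers and the ring ether are inert, and no other reducible group is present at this stage.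

**Step 8**
Reactants: 10 (1S)-1-[(2S,3R,4S,5S,6R)-6-(hydroxymethyl)-2,4,6-trimethyl-3,5-bis(triethylsilyloxy)oxan-2-yl]ethan-1-ol
Product: 11 (2S,3S,4S,5R,6R)-6-acetyl-2,4,6-trimethyl-3,5-bis(triethylsilyloxy)oxane-2-carbaldehyde
Conditions: Dess–Martin periodinane (3 equiv), NaHCO3, CH2Cl2, rt
Reagents that add atoms: none
Why: Double Dess–Martin oxidation gives the C3 aldehyde and the C9 methyl ketone in one operation; both flank quaternary carbons, so neither new carbonyl can epimerise an adjacent centre.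

**Step 9**
Reactants: 12 S-ethyl propanethioate
Product: 13 (Z)-{[1-(ethylsulfanyl)prop-1-en-1-yl]oxy}trimethylsilane
Conditions: LiN(iPr)2, THF, −78 °C; Me3SiCl; pentane, filtration
Reagents that add atoms: chlorotrimethylsilane C[Si](C)(C)Cl
Why: Kinetic enolisation of the thioester in THF (Ireland model) and O-silylation give the silyl ketene thioacetal with methyl trans to the silyloxy group.

**Step 10**
Reactants: 11 (2S,3S,4S,5R,6R)-6-acetyl-2,4,6-trimethyl-3,5-bis(triethylsilyloxy)oxane-2-carbaldehyde; 13 (Z)-{[1-(ethylsulfanyl)prop-1-en-1-yl]oxy}trimethylsilane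
Product: 14 S-ethyl (2R,3S)-3-[(2R,3S,4S,5R,6R)-6-acetyl-2,4,6-trimethyl-3,5-bis(triethylsilyloxy)oxan-2-yl]-3-hydroxy-2-methylpropanethioate
Conditions: MgBr2·OEt2 (3 equiv), 13 (3 equiv), CH2Cl2, −78 to −20 °C; aq. NH4Cl
Reagents that add atoms: none
Why: Chelation-controlled Mukaiyama aldol: magnesium bridges the aldehyde oxygen and the ring oxygen, the nucleophile attacks from the side of the axial C4 methyl (Cram chelate, sets C3) and the open antiperiplanar transition state of this thioester silyl ketene acetal gives the 2,3-anti product (sets C2), while the hindered methyl ketone does not react.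

**Step 11**
Reactants: 14 S-ethyl (2R,3S)-3-[(2R,3S,4S,5R,6R)-6-acetyl-2,4,6-trimethyl-3,5-bis(triethylsilyloxy)oxan-2-yl]-3-hydroxy-2-methylpropanethioate
Product: 15 S-ethyl (2R,3S)-3-[(2S,3S,4S,5R,6R)-6-acetyl-2,4,6-trimethyl-3,5-bis(triethylsilyloxy)oxan-2-yl]-3-[(tert-butyldimethylsilyl)oxy]-2-methylpropanethioate
Conditions: tBuMe2SiOTf, 2,6-lutidine, CH2Cl2, −78 to 0 °C
Reagents that add atoms: tert-butyldimethylsilyl trifluoromethanesulfonate CC(C)(C)[Si](C)(C)OS(=O)(=O)C(F)(F)F
Why: Silyl protection of the C3 hydroxyl with a group that outlasts the triethylsilyl ethers, so that O7 can later be acylated as the only free hydroxyl.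

**Step 12**
Reactants: 15 S-ethyl (2R,3S)-3-[(2S,3S,4S,5R,6R)-6-acetyl-2,4,6-trimethyl-3,5-bis(triethylsilyloxy)oxan-2-yl]-3-[(tert-butyldimethylsilyl)oxy]-2-methylpropanethioate
Product: 17 (3R,4S,4aS,6R,7R,8R,8aS)-6-acetyl-4-[(tert-butyldimethylsilyl)oxy]-7-hydroxy-3,4a,6,8-tetramethylhexahydro-2H,5H-pyrano[3,2-b]pyran-2-one, via diol thioester 16 (not isolated)
Conditions: HF·pyridine, pyridine, THF, 0 °C; then AgOCOCF3, Na2HPO4, benzene, rt
Reagents that add atoms: none
Why: Selective cleavage of the two triethylsilyl ethers, then silver-promoted thioester lactonisation (Masamune type) in which only O5 can reach C1 through a six-membered ring (O7 would need eight), closing ring B trans-fused and leaving O7–H free.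

**Step 13**
Reactants: 17 (3R,4S,4aS,6R,7R,8R,8aS)-6-acetyl-4-[(tert-butyldimethylsilyl)oxy]-7-hydroxy-3,4a,6,8-tetramethylhexahydro-2H,5H-pyrano[3,2-b]pyran-2-one; 18 (2E)-oct-2-enoic acid
Product: 19 (3R,4S,4aS,6R,7R,8S,8aS)-6-acetyl-4-[(tert-butyldimethylsilyl)oxy]-3,4a,6,8-tetramethyl-2-oxooctahydropyrano[3,2-b]pyran-7-yl (2E)-oct-2-enoate
Conditions: 18, 2,4,6-trichlorobenzoyl chloride, Et3N, THF, rt; then 17, 4-(dimethylamino)pyridine, toluene, 40 °C
Reagents that add atoms: none
Why: Yamaguchi esterification through the mixed anhydride acylates the hindered equatorial C7 hydroxyl with retention at C7 and without touching the E alkene.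

**Step 14**
Reactants: 19 (3R,4S,4aS,6R,7R,8S,8aS)-6-acetyl-4-[(tert-butyldimethylsilyl)oxy]-3,4a,6,8-tetramethyl-2-oxooctahydropyrano[3,2-b]pyran-7-yl (2E)-oct-2-enoate
Product: 20 Botcinin K
Conditions: HF·pyridine, THF, 0 °C to rt
Reagents that add atoms: none
Why: Fluoride-mediated desilylation under mildly acidic conditions frees the C3 hydroxyl without epimerising C2, opening the lactone or isomerising the enoate.

**Compound list**
1 | propanal | CCC=O | starting material
2 | methyl pyruvate (methyl 2-oxopropanoate) | CC(=O)C(=O)OC | starting material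
3 | methyl (2S)-2-hydroxy-2-methyl-3-oxopentanoate | COC(=O)[C@@](C)(O)C(=O)CC | intermediate
4 | (2E)-2-methylbut-2-enal (tiglic aldehyde) | C/C=C(\C)C=O | starting material
5 | methyl (2S,4R,5R,6E)-2,5-dihydroxy-2,4,6-trimethyl-3-oxooct-6-enoate | COC(=O)[C@@](C)(O)C(=O)[C@H](C)[C@@H](O)/C(C)=C/C | intermediate
6 | methyl (2S,3S,4R,5R,6E)-2,3,5-trihydroxy-2,4,6-trimethyloct-6-enoate | COC(=O)[C@@](C)(O)[C@@H](O)[C@H](C)[C@@H](O)/C(C)=C/C | intermediate
7 | methyl (2S,3S,4R,5R,6E)-2-hydroxy-2,4,6-trimethyl-3,5-bis(triethylsilyloxy)oct-6-enoate | COC(=O)[C@@](C)(O)[C@@H](O[Si](CC)(CC)CC)[C@H](C)[C@@H](O[Si](CC)(CC)CC)/C(C)=C/C | intermediate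
8 | methyl (2S,3S,4S,5R)-5-[(2R,3S)-2,3-dimethyloxiran-2-yl]-2-hydroxy-2,4-dimethyl-3,5-bis(triethylsilyloxy)pentanoate | COC(=O)[C@@](C)(O)[C@@H](O[Si](CC)(CC)CC)[C@H](C)[C@@H](O[Si](CC)(CC)CC)[C@]1(C)O[C@H]1C | intermediate
9 | methyl (2S,3S,4R,5R,6S)-6-[(1S)-1-hydroxyethyl]-2,4,6-trimethyl-3,5-bis(triethylsilyloxy)oxane-2-carboxylate | COC(=O)[C@@]1(C)O[C@@](C)([C@H](C)O)[C@H](O[Si](CC)(CC)CC)[C@@H](C)[C@@H]1O[Si](CC)(CC)CC | intermediate
10 | (1S)-1-[(2S,3R,4S,5S,6R)-6-(hydroxymethyl)-2,4,6-trimethyl-3,5-bis(triethylsilyloxy)oxan-2-yl]ethan-1-ol | OC[C@@]1(C)O[C@@](C)([C@H](C)O)[C@H](O[Si](CC)(CC)CC)[C@@H](C)[C@@H]1O[Si](CC)(CC)CC | intermediate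
11 | (2S,3S,4S,5R,6R)-6-acetyl-2,4,6-trimethyl-3,5-bis(triethylsilyloxy)oxane-2-carbaldehyde | O=C[C@@]1(C)O[C@@](C)(C(C)=O)[C@H](O[Si](CC)(CC)CC)[C@@H](C)[C@@H]1O[Si](CC)(CC)CC | intermediate
12 | S-ethyl propanethioate | CCC(=O)SCC | starting material
13 | (Z)-{[1-(ethylsulfanyl)prop-1-en-1-yl]oxy}trimethylsilane | C/C=C(\SCC)O[Si](C)(C)C | intermediate
14 | S-ethyl (2R,3S)-3-[(2R,3S,4S,5R,6R)-6-acetyl-2,4,6-trimethyl-3,5-bis(triethylsilyloxy)oxan-2-yl]-3-hydroxy-2-methylpropanethioate | CCSC(=O)[C@H](C)[C@H](O)[C@@]1(C)O[C@@](C)(C(C)=O)[C@H](O[Si](CC)(CC)CC)[C@@H](C)[C@@H]1O[Si](CC)(CC)CC | intermediate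
15 | S-ethyl (2R,3S)-3-[(2S,3S,4S,5R,6R)-6-acetyl-2,4,6-trimethyl-3,5-bis(triethylsilyloxy)oxan-2-yl]-3-[(tert-butyldimethylsilyl)oxy]-2-methylpropanethioate | CCSC(=O)[C@H](C)[C@H](O[Si](C)(C)C(C)(C)C)[C@@]1(C)O[C@@](C)(C(C)=O)[C@H](O[Si](CC)(CC)CC)[C@@H](C)[C@@H]1O[Si](CC)(CC)CC | intermediate
16 | S-ethyl (2R,3S)-3-[(2S,3S,4S,5R,6R)-6-acetyl-3,5-dihydroxy-2,4,6-trimethyloxan-2-yl]-3-[(tert-butyldimethylsilyl)oxy]-2-methylpropanethioate (diol thioester) | CCSC(=O)[C@H](C)[C@H](O[Si](C)(C)C(C)(C)C)[C@@]1(C)O[C@@](C)(C(C)=O)[C@H](O)[C@@H](C)[C@@H]1O | intermediate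
17 | (3R,4S,4aS,6R,7R,8R,8aS)-6-acetyl-4-[(tert-butyldimethylsilyl)oxy]-7-hydroxy-3,4a,6,8-tetramethylhexahydro-2H,5H-pyrano[3,2-b]pyran-2-one | O[C@@H]1[C@@H](C)[C@@H]2OC(=O)[C@H](C)[C@H](O[Si](C)(C)C(C)(C)C)[C@@]2(C)O[C@@]1(C)C(C)=O | intermediate
18 | (2E)-oct-2-enoic acid | CCCCC/C=C/C(=O)O | starting material
19 | (3R,4S,4aS,6R,7R,8S,8aS)-6-acetyl-4-[(tert-butyldimethylsilyl)oxy]-3,4a,6,8-tetramethyl-2-oxooctahydropyrano[3,2-b]pyran-7-yl (2E)-oct-2-enoate | CCCCC/C=C/C(=O)O[C@@H]1[C@@H](C)[C@@H]2OC(=O)[C@H](C)[C@H](O[Si](C)(C)C(C)(C)C)[C@@]2(C)O[C@@]1(C)C(C)=O | intermediate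
20 | Botcinin K, (3R,4S,4aR,6R,7R,8S,8aS)-6-acetyl-4-hydroxy-3,4a,6,8-tetramethyl-2-oxooctahydropyrano[3,2-b]pyran-7-yl (2E)-oct-2-enoate (botcinin numbering 2R,3S,4R,5S,6S,7R,8R) | CCCCC/C=C/C(=O)O[C@@H]1[C@@H](C)[C@@H]2OC(=O)[C@H](C)[C@H](O)[C@@]2(C)O[C@@]1(C)C(C)=O | target

**Step count and risks**
Total steps: 14. Longest linear sequence: 13 (steps 1–8 and 10–14; step 9 is a one-step side branch).

Steps most likely to fail:

Step 1 (crossed benzoin with an enolisable, small α-keto ester: aldol side reactions, propanal homocoupling, uncertain ee). Fallback, setting out from 1 and returning at 3: a zinc Reformatsky reaction of 1 with methyl 2-bromopropanoate gives methyl 3-hydroxy-2-methylpentanoate F1; Dess–Martin oxidation gives methyl 2-methyl-3-oxopentanoate F2; catalytic enantioselective α-hydroxylation of this β-keto ester (cumene hydroperoxide with a cinchona-derived phase-transfer catalyst) gives 3. The quaternary carbinol is then made by electrophilic oxygenation of an enolate instead of by acyl-anion addition.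

Step 2 (face selection rests on the proposed titanium chelate, since methyl and ester at C4 differ little in size). Fallback, setting out from 3 and returning at 5: silylation (Me3SiCl, imidazole) gives methyl (2S)-2-methyl-3-oxo-2-(trimethylsilyloxy)pentanoate F3; a reagent-controlled Paterson aldol with 4 through the Z enol diisopinocampheylborinate (diisopinocampheylboron triflate, iPr2NEt, then oxidative work-up) gives methyl (2S,4R,5R,6E)-5-hydroxy-2,4,6-trimethyl-3-oxo-2-(trimethylsilyloxy)oct-6-enoate F4; citric acid in methanol removes the silyl group to give 5. Stereocontrol moves from the substrate chelate to the chiral boron ligands.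

Step 6 (a hindered tertiary alcohol must open a tertiary epoxide carbon; silyl-ether participation or semipinacol shift could compete). Fallback, setting out from 7 (step 5 is skipped) and returning at 11: intramolecular oxymercuration with Hg(OCOCF3)2 in CH2Cl2 is reversible, so the chair with the C8 methyl axial and the larger 1-mercurioethyl group equatorial is selected, giving the C9 trifluoroacetoxymercurio analogue of 9 F5. Oxidative demercuration (NaBH4, O2, DMF) gives 9 together with its C9 epimer F6. The mixture is taken through step 7, where F6 gives the C9 epimer of 10 F7, and step 8, and both series converge on 11, in which C9 is no longer stereogenic.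

**Further compounds**
F1 | step 1 | methyl 3-hydroxy-2-methylpentanoate (diastereomer mixture) | CCC(O)C(C)C(=O)OC
F2 | step 1 | methyl 2-methyl-3-oxopentanoate (racemic) | CCC(=O)C(C)C(=O)OC
F3 | step 2 | methyl (2S)-2-methyl-3-oxo-2-(trimethylsilyloxy)pentanoate | COC(=O)[C@@](C)(O[Si](C)(C)C)C(=O)CC
F4 | step 2 | methyl (2S,4R,5R,6E)-5-hydroxy-2,4,6-trimethyl-3-oxo-2-(trimethylsilyloxy)oct-6-enoate | COC(=O)[C@@](C)(O[Si](C)(C)C)C(=O)[C@H](C)[C@@H](O)/C(C)=C/C
F5 | step 6 | C9 trifluoroacetoxymercurio analogue of 9 (HgOCOCF3 in place of the C9 hydroxyl, same configuration at every centre) | COC(=O)[C@@]1(C)O[C@@](C)([C@H](C)[Hg]OC(=O)C(F)(F)F)[C@H](O[Si](CC)(CC)CC)[C@@H](C)[C@@H]1O[Si](CC)(CC)CC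
F6 | step 6 | C9 epimer of 9, methyl (2S,3S,4R,5R,6S)-6-[(1R)-1-hydroxyethyl]-2,4,6-trimethyl-3,5-bis(triethylsilyloxy)oxane-2-carboxylate | COC(=O)[C@@]1(C)O[C@@](C)([C@@H](C)O)[C@H](O[Si](CC)(CC)CC)[C@@H](C)[C@@H]1O[Si](CC)(CC)CC
F7 | step 6 | C9 epimer of 10, (1R)-1-[(2S,3R,4S,5S,6R)-6-(hydroxymethyl)-2,4,6-trimethyl-3,5-bis(triethylsilyloxy)oxan-2-yl]ethan-1-ol | OC[C@@]1(C)O[C@@](C)([C@@H](C)O)[C@H](O[Si](CC)(CC)CC)[C@@H](C)[C@@H]1O[Si](CC)(CC)CC
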